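**Retrosynthetic overview**

- The target is cut first at the methylene bridge (Mannich/quinone-methide-type alkylation), which gives a chiral 2-hexanoyl-4-methyl-4-prenyl trione (ring A) and the symmetric 2,6-dihydroxy-4-methoxyhexanophenone (ring B), whose two free positions are equivalent.
- Ring A is cut at C3–C4 and C1–C6, a [3+3] double C-acylation: the ketone unit C4–C5(O)–C6 comes from a geometrically defined silyl enolate of 3,6-dimethylhept-5-en-2-one, and the 2-hexanoylmalonyl unit C1–C2–C3 comes from a masked bis(phenyl ester).
- Enabling feature: ring A is a cyclohexane-1,3,5-trione in which the oxygen-bearing carbons C1, C3, C5 alternate with C2, C4, C6, so every ring bond joins an acyl carbon to an α-carbon and the C5 carbonyl has two nucleophilic α-positions. C4 is quaternary, so acylation there cannot be diverted to an aromatic 2-pyranone.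
- Stereocontrol: the methyl/prenyl distinction at C4 is encoded in the enolate geometry (1,4-hydrosilylation of an α-methylene ketone puts the new methyl cis to oxygen); a chiral ammonium cation then only has to select the enolate face.
- Ring order: ring A is the only ring formed (key step); ring B is bought as phloroglucinol, then acylated and para-O-methylated.

Key step: step 6

Remark: enolised tricarbonyl compounds are written as one tautomer and CIP descriptors refer to the tautomer drawn; the catalyst pseudo-enantiomer that gives the required sense of induction in step 6 is chosen by trial.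

**Step 1**
Reactants: 1 methyl acetoacetate; 2 prenyl bromide (1-bromo-3-methylbut-2-ene)
Product: 3 methyl 2-acetyl-5-methylhex-4-enoate (racemic)
Conditions: K2CO3, acetone, reflux
Reagents that add atoms: none
Why: Acetoacetic ester alkylation (SN2 of the β-keto ester enolate on the primary allylic bromide) should give the mono-prenylated product; its α-stereocentre is racemic and is destroyed in step 2.

**Step 2**
Reactants: 3 methyl 2-acetyl-5-methylhex-4-enoate
Product: 6 6-methyl-3-methylidenehept-5-en-2-one, via lithium 2-acetyl-5-methylhex-4-enoate 4 (not isolated), via Mannich acid 5 (not isolated)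
Conditions: LiOH·H2O, THF/H2O, 0 → 25 °C; then Et2NH·HCl, 37% aq. HCHO, 25 → 55 °C
Reagents that add atoms: formaldehyde, C=O
Why: Saponification followed by a decarboxylative Mannich methylenation (Mannich addition of the β-keto carboxylate to the iminium ion, then loss of CO2 and diethylamine) is a standard route to α-methylene ketones and places the methylidene group on the carbon that carried the ester; no stereocentre remains.

**Step 3**
Reactants: 6 6-methyl-3-methylidenehept-5-en-2-one
Product: 7 (E)-[(3,6-dimethylhepta-2,5-dien-2-yl)oxy]dimethyl(phenyl)silane (silyloxy group cis to the 3-methyl group)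
Conditions: PhMe2SiH, RhCl(PPh3)3 (0.5 mol %), toluene, 50 °C
Reagents that add atoms: dimethyl(phenyl)silane, C[SiH](C)c1ccccc1
Why: Rhodium-catalysed 1,4-hydrosilylation of an enone with a monohydrosilane delivers silicon to oxygen and hydride to the methylidene carbon through the s-cis conformer, so the new methyl group should end up cis to the silyloxy group while the trisubstituted prenyl alkene is left untouched.

**Step 4**
Reactants: 8 diphenyl malonate; 9 hexanoyl chloride
Product: 10 diphenyl 2-hexanoylpropanedioate (enolised)
Conditions: MgCl2, Et3N, MeCN, 0 → 25 °C; then 1 M HCl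
Reagents that add atoms: none
Why: Magnesium chloride/triethylamine-mediated C-acylation of a malonate (Claisen-type acylation of the magnesium enolate) should give the 2-acylmalonate, which is held as its chelated enolate and is therefore not acylated a second time.

**Step 5**
Reactants: 10 diphenyl 2-hexanoylpropanedioate
Product: 11 diphenyl 2-(1-methoxyhexylidene)propanedioate
Conditions: Me3SiCHN2 (2 M in hexanes), toluene/MeOH 9:1, 0 °C
Reagents that add atoms: trimethylsilyldiazomethane, C[Si](C)(C)C=[N+]=[N-]
Why: Diazomethane-type O-methylation of the strongly acidic enol removes the proton that would quench the enolate in step 6 and, because the two esters are identical, creates no geometric isomers.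

**Step 6**
Reactants: 7 (E)-[(3,6-dimethylhepta-2,5-dien-2-yl)oxy]dimethyl(phenyl)silane; 11 diphenyl 2-(1-methoxyhexylidene)propanedioate
Product: 14 (4S)-2-hexanoyl-3,5-dihydroxy-4-methyl-4-(3-methylbut-2-en-1-yl)cyclohexa-2,5-dien-1-one, via acyclic keto ester 12 (not isolated), via cyclic methyl enol ether 13 (not isolated)
Conditions: O-allyl-N-(9-anthracenylmethyl)cinchoninium or -cinchonidinium bromide (10 mol %, the pseudo-enantiomer that delivers the 4S keto ester 12), NaOPh (10 mol %), THF, −40 °C; then LiN(SiMe3)2 (2.2 equiv), −78 → 0 °C; then 1 M aq. HCl, THF, 25 °C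
Reagents that add atoms: water, O
Why: Proposed new method: phenoxide from the chiral ammonium phenoxide attacks silicon of 7 and releases an ammonium-paired tetrasubstituted enolate, which adds to one phenyl ester carbonyl of 11 and expels phenoxide (this turns the catalyst over and makes the C3–C4 bond and the quaternary centre of 12); LiN(SiMe3)2 then deprotonates the acetyl methyl group of 12, the enolate closes ring A on the second phenyl ester (C1–C6 bond, 13), and aqueous acid hydrolyses the vinylogous methyl ester to the hexanoyl group. The closest known reaction types are Lewis-base-catalysed Mukaiyama-type domino reactions of silyl enolates under chiral quaternary ammonium phenoxides in which an expelled phenoxide carries the chain, catalytic enantioselective C-acylation of silyl ketene acetals to quaternary centres, and base-mediated Claisen cyclisation of δ-keto esters to cyclohexane-1,3-diones; new here are the ketone-derived tetrasubstituted silyl enolate and the aryl ester as intermolecular acyl donor in the asymmetric event. Ring A is closed in the 6-(enolendo)-exo-trig mode. The C4 configuration is set in the first acylation by the chiral cation, which only has to select one π-face of the enolate because the methyl/prenyl distinction is already fixed in the double-bond geometry from step 3. The step needs C- over O-acylation and ester-carbonyl over β-carbon attack: O-acylation by a phenyl ester is reversible under phenoxide whereas C-acylation is not, the β-carbon of 11 is fully substituted and deactivated by the methoxy group, 11 has no acidic O–H to quench the enolate, and the quaternary C4 rules out lactonisation to an aromatic 2-pyranone, so the second acylation can end only on carbon C6.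

**Step 7**
Reactants: 15 phloroglucinol; 9 hexanoyl chloride
Product: 16 1-(2,4,6-trihydroxyphenyl)hexan-1-one
Conditions: AlCl3, CH2Cl2/PhNO2, 25 → 60 °C; then ice/HCl
Reagents that add atoms: none
Why: Friedel–Crafts acylation of the symmetric triphenol should stop after one acylation because the chelated aryl ketone is deactivated.

**Step 8**
Reactants: 16 1-(2,4,6-trihydroxyphenyl)hexan-1-one
Product: 17 1-(2,6-dihydroxy-4-methoxyphenyl)hexan-1-one
Conditions: Me2SO4 (1.0 equiv), K2CO3, acetone, 25 °C
Reagents that add atoms: dimethyl sulfate, COS(=O)(=O)OC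
Why: Williamson etherification should take place at the para-hydroxyl, the only one not hydrogen-bonded to the ketone and the most acidic, which leaves a symmetric arene with two equivalent free ring positions.

**Step 9**
Reactants: 14 (4S)-2-hexanoyl-3,5-dihydroxy-4-methyl-4-(3-methylbut-2-en-1-yl)cyclohexa-2,5-dien-1-one; 17 1-(2,6-dihydroxy-4-methoxyphenyl)hexan-1-one
Product: 20 (4S)-2-hexanoyl-6-[(3-hexanoyl-2,4-dihydroxy-6-methoxyphenyl)methyl]-3,5-dihydroxy-4-methyl-4-(3-methylbut-2-en-1-yl)cyclohexa-2,5-dien-1-one, via Mannich base hydroiodide 18 (not isolated), via methylidene trione 19 (not isolated)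
Conditions: CH2=NMe2+ I− (1.05 equiv), MeCN, 25 °C; then 17 (3 equiv), 1,4-dioxane, 80 °C
Reagents that add atoms: N,N-dimethylmethyleneiminium iodide (Eschenmoser's salt), C[N+](C)=C.[I-]
Why: Mannich aminomethylation at C6, the only free ring carbon of 14, then thermal loss of dimethylamine to the quinone-methide-like methylidene trione and Friedel–Crafts-type Michael addition of the electron-rich arene at one of its two equivalent positions should give the methylene-bridged dimer; the quaternary stereocentre is not touched.

**Compound list**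

1 | methyl acetoacetate | COC(=O)CC(C)=O | starting material
2 | prenyl bromide (1-bromo-3-methylbut-2-ene) | CC(C)=CCBr | starting material
3 | methyl 2-acetyl-5-methylhex-4-enoate (racemic) | COC(=O)C(CC=C(C)C)C(C)=O | intermediate
4 | lithium 2-acetyl-5-methylhex-4-enoate (racemic, not isolated) | [Li+].[O-]C(=O)C(CC=C(C)C)C(C)=O | intermediate
5 | 2-acetyl-2-[(diethylamino)methyl]-5-methylhex-4-enoic acid (racemic Mannich acid, not isolated) | CCN(CC)CC(CC=C(C)C)(C(C)=O)C(=O)O | intermediate
6 | 6-methyl-3-methylidenehept-5-en-2-one | CC(=O)C(=C)CC=C(C)C | intermediate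
7 | (E)-[(3,6-dimethylhepta-2,5-dien-2-yl)oxy]dimethyl(phenyl)silane (silyloxy cis to 3-methyl) | C/C(O[Si](C)(C)c1ccccc1)=C(/C)CC=C(C)C | intermediate
8 | diphenyl malonate | O=C(CC(=O)Oc1ccccc1)Oc1ccccc1 | starting material
9 | hexanoyl chloride | CCCCCC(=O)Cl | starting material
10 | diphenyl 2-hexanoylpropanedioate (enolised) | CCCCCC(=O)C(C(=O)Oc1ccccc1)C(=O)Oc1ccccc1 | intermediate
11 | diphenyl 2-(1-methoxyhexylidene)propanedioate | CCCCCC(OC)=C(C(=O)Oc1ccccc1)C(=O)Oc1ccccc1 | intermediate
12 | phenyl (4S)-4-acetyl-2-(1-methoxyhexylidene)-4,7-dimethyl-3-oxooct-6-enoate (hexylidene geometry undefined, not isolated) | CCCCCC(OC)=C(C(=O)Oc1ccccc1)C(=O)[C@@](C)(CC=C(C)C)C(C)=O | intermediate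
13 | (4S)-2-(1-methoxyhexylidene)-4-methyl-4-(3-methylbut-2-en-1-yl)cyclohexane-1,3,5-trione (present as lithium enolate, not isolated) | CCCCCC(OC)=C1C(=O)[C@@](C)(CC=C(C)C)C(=O)CC1=O | intermediate
14 | (4S)-2-hexanoyl-3,5-dihydroxy-4-methyl-4-(3-methylbut-2-en-1-yl)cyclohexa-2,5-dien-1-one | CCCCCC(=O)C1=C(O)[C@@](C)(CC=C(C)C)C(O)=CC1=O | intermediate
15 | phloroglucinol (benzene-1,3,5-triol) | Oc1cc(O)cc(O)c1 | starting material
16 | 1-(2,4,6-trihydroxyphenyl)hexan-1-one | CCCCCC(=O)c1c(O)cc(O)cc1O | intermediate
17 | 1-(2,6-dihydroxy-4-methoxyphenyl)hexan-1-one | CCCCCC(=O)c1c(O)cc(OC)cc1O | intermediate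
18 | (4S)-6-[(dimethylamino)methyl]-2-hexanoyl-3,5-dihydroxy-4-methyl-4-(3-methylbut-2-en-1-yl)cyclohexa-2,5-dien-1-one hydroiodide (not isolated) | CCCCCC(=O)C1=C(O)[C@@](C)(CC=C(C)C)C(O)=C(C[NH+](C)C)C1=O.[I-] | intermediate
19 | (4R as drawn; same spatial arrangement as 14)-2-hexanoyl-3-hydroxy-4-methyl-6-methylidene-4-(3-methylbut-2-en-1-yl)cyclohex-2-ene-1,5-dione (not isolated) | CCCCCC(=O)C1=C(O)[C@@](C)(CC=C(C)C)C(=O)C(=C)C1=O | intermediate
20 | (4S)-2-hexanoyl-6-[(3-hexanoyl-2,4-dihydroxy-6-methoxyphenyl)methyl]-3,5-dihydroxy-4-methyl-4-(3-methylbut-2-en-1-yl)cyclohexa-2,5-dien-1-one (CNP0108719.1) | CCCCCC(=O)C1=C(O)[C@@](C)(CC=C(C)C)C(O)=C(Cc2c(OC)cc(O)c(C(=O)CCCCC)c2O)C1=O | target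

**Step count and risks**

Total step count: 9. Longest linear sequence: 5 (steps 1, 2, 3, 6, 9).

Steps most likely to fail:

1. Step 6 (Proposed new method). The ion-paired enolate may show low facial selectivity, made worse by any loss of geometric purity of 7. Proton transfer from the γ-CH2 of 11 or attack at its β-carbon may compete with acyl transfer, and phenoxide turnover may stall. The fallback sets out from 7 and 11 and comes back at 14 using known chemistry:
   - 7 is cleaved with MeLi (THF, 0 °C) to lithium (E)-3,6-dimethylhepta-2,5-dien-2-olate F1.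
   - F1 is C-acylated by 11 at −78 °C (Claisen-type acylation of a lithium enolate by a phenyl ester) to racemic phenyl 4-acetyl-2-(1-methoxyhexylidene)-4,7-dimethyl-3-oxooct-6-enoate F2.
   - LiN(SiMe3)2 closes the ring to racemic 2-(1-methoxyhexylidene)-4-methyl-4-(3-methylbut-2-en-1-yl)cyclohexane-1,3,5-trione F3, and aqueous HCl gives racemic 2-hexanoyl-3,5-dihydroxy-4-methyl-4-(3-methylbut-2-en-1-yl)cyclohexa-2,5-dien-1-one F4.
   - The strongly acidic F4 is resolved by fractional crystallisation of its salts with (S)-1-phenylethylamine: the (S)-1-phenylethylammonium salt of the (4S)-acid F5 is acidified to 14, while the (S)-1-phenylethylammonium salt of the (4R)-acid F6 is set aside. Which salt crystallises has to be established, and the (R)-amine would be used if needed.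

2. Step 9. Self-condensation or double alkylation of the arene may compete with the cross-coupling, and prolonged heating may cyclise the prenyl group onto an enol oxygen. The fallback sets out from 17 and 14 and comes back at 20:
   - 17 is formylated (Vilsmeier–Haack, POCl3/DMF) to 3-hexanoyl-2,4-dihydroxy-6-methoxybenzaldehyde F7.
   - F7 and 14 are condensed under L-proline catalysis in the presence of a Hantzsch ester (CH2Cl2, 25 °C) to the Knoevenagel adduct, the arylidene trione F8, which is reduced in the same flask by transfer hydrogenation (organocatalytic reductive alkylation of a cyclic 1,3-dicarbonyl) to 20.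

3. Step 2. The β-keto acid may decarboxylate before the Mannich addition, and the α-methylene ketone may polymerise or dimerise during isolation. The fallback sets out from 2 and comes back at 6:
   - Triethyl phosphonoacetate is alkylated with 2 (NaH, THF) to ethyl 2-(diethoxyphosphoryl)-5-methylhex-4-enoate F9.
   - Horner–Wadsworth–Emmons reaction with aqueous formaldehyde (K2CO3) gives ethyl 5-methyl-2-methylidenehex-4-enoate F10.
   - MeNHOMe·HCl/iPrMgCl converts F10 into the Weinreb amide N-methoxy-N,5-dimethyl-2-methylidenehex-4-enamide F11, and MeMgBr (THF, −78 °C) gives 6.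

**Further compounds**

F1 | step 6 | lithium (E)-3,6-dimethylhepta-2,5-dien-2-olate | C/C([O-])=C(/C)CC=C(C)C.[Li+]
F2 | step 6 | racemic phenyl 4-acetyl-2-(1-methoxyhexylidene)-4,7-dimethyl-3-oxooct-6-enoate | CCCCCC(OC)=C(C(=O)Oc1ccccc1)C(=O)C(C)(CC=C(C)C)C(C)=O
F3 | step 6 | racemic 2-(1-methoxyhexylidene)-4-methyl-4-(3-methylbut-2-en-1-yl)cyclohexane-1,3,5-trione | CCCCCC(OC)=C1C(=O)C(C)(CC=C(C)C)C(=O)CC1=O
F4 | step 6 | racemic 2-hexanoyl-3,5-dihydroxy-4-methyl-4-(3-methylbut-2-en-1-yl)cyclohexa-2,5-dien-1-one | CCCCCC(=O)C1=C(O)C(C)(CC=C(C)C)C(O)=CC1=O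
F5 | step 6 | (S)-1-phenylethylammonium salt of the (4S)-acid | CCCCCC(=O)C1=C([O-])[C@@](C)(CC=C(C)C)C(O)=CC1=O.C[C@H]([NH3+])c1ccccc1
F6 | step 6 | (S)-1-phenylethylammonium salt of the (4R)-acid | CCCCCC(=O)C1=C([O-])[C@](C)(CC=C(C)C)C(O)=CC1=O.C[C@H]([NH3+])c1ccccc1
F7 | step 9 | 3-hexanoyl-2,4-dihydroxy-6-methoxybenzaldehyde | CCCCCC(=O)c1c(O)cc(OC)c(C=O)c1O
F8 | step 9 | 2-hexanoyl-6-[(3-hexanoyl-2,4-dihydroxy-6-methoxyphenyl)methylidene]-3-hydroxy-4-methyl-4-(3-methylbut-2-en-1-yl)cyclohex-2-ene-1,5-dione (quaternary centre as in 14) | CCCCCC(=O)C1=C(O)[C@@](C)(CC=C(C)C)C(=O)C(=Cc2c(OC)cc(O)c(C(=O)CCCCC)c2O)C1=O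
F9 | step 2 | ethyl 2-(diethoxyphosphoryl)-5-methylhex-4-enoate | CCOC(=O)C(CC=C(C)C)P(=O)(OCC)OCC
F10 | step 2 | ethyl 5-methyl-2-methylidenehex-4-enoate | CCOC(=O)C(=C)CC=C(C)C
F11 | step 2 | N-methoxy-N,5-dimethyl-2-methylidenehex-4-enamide | CON(C)C(=O)C(=C)CC=C(C)C
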